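**Plan**
- The retrosynthesis cuts O1–C2 of ring C (phenol addition to an ynone), then C4a–C8a of ring A (6π closure of a dienylketene), then C5–C6 (alkenyllithium plus dimethyl squarate) and C3–C4 (acetylide plus (E)-3-iodoacrolein).
- Enabling feature: ring A carries four contiguous oxygenated carbons, C6, C7, C8 (OMe) and C8a (bonded to O1), which are the four carbons of squaric acid; C5–H and C4a are a two-carbon alkene.
- Forward: the ring B alkyne is added to iodoacrolein, the alkenyl iodide is lithiated and added to dimethyl squarate, thermolysis builds ring A, and desilylation, oxidation and amine-promoted closure give ring C.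
- Stereochemistry: the target is achiral. The carbinol and cyclobutenone sp3 centres are carried as mixtures and erased. The E alkene comes from (E)-3-iodoacrolein.

Key step: step 8

Remark: ethyl propiolate, 3-hydroxy-4,5-dimethoxybenzaldehyde and dimethyl squarate are taken as commercial; all chiral intermediates are racemic or diastereomeric mixtures, which has no consequence for the target.

**Step 1**
Reactants: 1 ethyl propiolate
Product: 2 ethyl (Z)-3-iodoacrylate
Conditions: NaI, AcOH, 70 °C
Reagents that add atoms: sodium iodide [Na+].[I-]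
Why: Conjugate hydroiodination of the ynoate proceeds by anti addition of iodide and a proton, so the Z β-iodoacrylate should form under kinetic control.

**Step 2**
Reactants: 2 ethyl (Z)-3-iodoacrylate
Product: 4 (E)-3-iodoacrolein, via (Z)-3-iodoacrolein 3 (not isolated)
Conditions: i-Bu2AlH (1.05 equiv), CH2Cl2, −78 °C; aq. HCl work-up; then cat. I2, CH2Cl2, rt; used at once as a solution
Reagents that add atoms: none
Why: Partial ester reduction at low temperature should stop at the aldehyde because the tetrahedral aluminium hemiacetal persists until work-up, and the Z β-iodoenal should equilibrate to the more stable E isomer by reversible iodine addition–elimination.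

**Step 3**
Reactants: 5 3-hydroxy-4,5-dimethoxybenzaldehyde
Product: 6 3,4-dimethoxy-5-(triisopropylsilyloxy)benzaldehyde
Conditions: TIPSCl, imidazole, DMF, rt
Reagents that add atoms: triisopropylsilyl chloride CC(C)[Si](Cl)(C(C)C)C(C)C
Why: Imidazole-mediated silylation of a phenol is routine, and the hindered aryl TIPS ether should tolerate carbonate in methanol and the organolithium steps that follow.

**Step 4**
Reactants: 6 3,4-dimethoxy-5-(triisopropylsilyloxy)benzaldehyde
Product: 7 (5-ethynyl-2,3-dimethoxyphenoxy)triisopropylsilane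
Conditions: dimethyl (1-diazo-2-oxopropyl)phosphonate, K2CO3, MeOH, 0 °C to rt
Reagents that add atoms: Ohira–Bestmann reagent CC(=O)C(=[N+]=[N-])P(=O)(OC)OC
Why: Ohira–Bestmann alkynylation (Seyferth–Gilbert homologation) should convert the non-enolisable aryl aldehyde into the terminal alkyne by olefination with the diazomethylphosphonate anion, loss of N2 and 1,2-shift.

**Step 5**
Reactants: 7 (5-ethynyl-2,3-dimethoxyphenoxy)triisopropylsilane; 4 (E)-3-iodoacrolein
Product: 9 (E)-5-(3,4-dimethoxy-5-triisopropylsilyloxyphenyl)-1-iodopent-1-en-4-yn-3-ol (racemic), via lithium acetylide 8 (not isolated)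
Conditions: n-BuLi, THF, −78 °C; then 4, −78 °C; aq. NH4Cl
Reagents that add atoms: none
Why: The hard lithium acetylide should add 1,2 to the enal carbonyl and leave the vinylic iodide untouched, giving the carbinol as a racemate that needs no control.

**Step 6**
Reactants: 9 (E)-5-(3,4-dimethoxy-5-triisopropylsilyloxyphenyl)-1-iodopent-1-en-4-yn-3-ol
Product: 10 tert-butyl{[(E)-5-(3,4-dimethoxy-5-triisopropylsilyloxyphenyl)-1-iodopent-1-en-4-yn-3-yl]oxy}dimethylsilane (racemic)
Conditions: TBSCl, imidazole, DMF, rt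
Reagents that add atoms: tert-butyldimethylsilyl chloride CC(C)(C)[Si](C)(C)Cl
Why: Standard silylation of a secondary alcohol masks the only acidic O–H, so that step 7 generates a single nucleophilic site.

**Step 7**
Reactants: 10 tert-butyl{[(E)-5-(3,4-dimethoxy-5-triisopropylsilyloxyphenyl)-1-iodopent-1-en-4-yn-3-yl]oxy}dimethylsilane; 11 dimethyl squarate
Product: 14 4-[(E)-3-(tert-butyldimethylsilyloxy)-5-(3,4-dimethoxy-5-triisopropylsilyloxyphenyl)pent-1-en-4-ynyl]-2,3,4-trimethoxycyclobut-2-en-1-one (diastereomer mixture), via alkenyllithium 12 (not isolated), via lithium cyclobutenolate 13 (not isolated)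
Conditions: t-BuLi (2.1 equiv), Et2O, −78 °C; cannulated into 11 (1.2 equiv), THF, −78 °C; then MeOTf, −78 to 0 °C
Reagents that add atoms: methyl triflate COS(=O)(=O)C(F)(F)F
Why: Iodine–lithium exchange should give the E alkenyllithium with retention, which adds 1,2 to one of the two equivalent squarate carbonyls, and the tertiary alkoxide is then O-methylated by MeOTf (known squarate mono-addition with alkoxide trapping).

**Step 8**
Reactants: 14 4-[(E)-3-(tert-butyldimethylsilyloxy)-5-(3,4-dimethoxy-5-triisopropylsilyloxyphenyl)pent-1-en-4-ynyl]-2,3,4-trimethoxycyclobut-2-en-1-one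
Product: 17 6-[1-(tert-butyldimethylsilyloxy)-3-(3,4-dimethoxy-5-triisopropylsilyloxyphenyl)prop-2-ynyl]-2,3,4-trimethoxyphenol (racemic), via dienylketene 15 (not isolated), via cyclohexadienone 16 (not isolated)
Conditions: toluene (0.02 M, degassed), 110 °C
Reagents that add atoms: none
Why: Heating should open the C1–C4 bond of the cyclobutenone by conrotatory 4π electrocyclic ring opening to dienylketene 15, whose ketene carbon (future C8a) then bonds to the alkene terminus (future C4a) in a disrotatory 6π electrocyclisation that closes ring A as a six-membered carbocycle; tautomerisation of dienone 16 gives the phenol. The closest known reaction type is the Moore ring expansion of 4-alkenyl-4-alkoxy- or 4-hydroxycyclobutenones from squarates to oxygenated phenols and hydroquinones. The step needs the alkenyl group to turn inward toward the ketene, and this is secured by the 4-methoxy donor, which prefers outward rotation. The ring A pattern cannot scramble, because the squarate is symmetric and carries a single alkenyl group: the former squarate carbons become C6, C7, C8 and C8a, and the ketene oxygen emerges as the only free phenol, the future O1. No lasting stereocentre is created, since the sp3 carbon of 16 is lost on aromatisation and the carbinol centre is carried through as a racemate. High dilution should suppress intermolecular trapping of the ketene.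

**Step 9**
Reactants: 17 6-[1-(tert-butyldimethylsilyloxy)-3-(3,4-dimethoxy-5-triisopropylsilyloxyphenyl)prop-2-ynyl]-2,3,4-trimethoxyphenol
Product: 18 6-[1-hydroxy-3-(3-hydroxy-4,5-dimethoxyphenyl)prop-2-ynyl]-2,3,4-trimethoxyphenol (racemic)
Conditions: Bu4NF (3 equiv), AcOH (3 equiv), THF, 0 °C to rt
Reagents that add atoms: none
Why: Fluoride-driven Si–O cleavage should remove the alkyl TBS and the aryl TIPS ether together, with acetic acid buffering the phenoxide and alkoxide.

**Step 10**
Reactants: 18 6-[1-hydroxy-3-(3-hydroxy-4,5-dimethoxyphenyl)prop-2-ynyl]-2,3,4-trimethoxyphenol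
Product: 19 1-(2-hydroxy-3,4,5-trimethoxyphenyl)-3-(3-hydroxy-4,5-dimethoxyphenyl)prop-2-yn-1-one
Conditions: activated MnO2 (excess), CH2Cl2, rt
Reagents that add atoms: none
Why: Manganese dioxide selectively oxidises benzylic and propargylic alcohols, a known way to ortho-hydroxyaryl ynones, and the product is stabilised by its phenol–carbonyl hydrogen bond.

**Step 11**
Reactants: 19 1-(2-hydroxy-3,4,5-trimethoxyphenyl)-3-(3-hydroxy-4,5-dimethoxyphenyl)prop-2-yn-1-one
Product: 21 2-(3-hydroxy-4,5-dimethoxyphenyl)-6,7,8-trimethoxy-4H-chromen-4-one, via enaminone 20 (not isolated)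
Conditions: Et2NH, EtOH, rt to 60 °C
Reagents that add atoms: none
Why: Conjugate addition of the amine gives a β-enaminone whose β-carbon is attacked by the ortho phenol in a 6-endo oxa-Michael addition–elimination that expels Et2NH and forms ring C, a pathway that should disfavour 5-exo closure to the aurone.

**Compound list**
1 | ethyl propiolate | C#CC(=O)OCC | starting material
2 | ethyl (Z)-3-iodoacrylate | CCOC(=O)/C=C\I | intermediate
3 | (Z)-3-iodoacrolein | O=C/C=C\I | intermediate
4 | (E)-3-iodoacrolein | O=C/C=C/I | intermediate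
5 | 3-hydroxy-4,5-dimethoxybenzaldehyde | COc1cc(C=O)cc(O)c1OC | starting material
6 | 3,4-dimethoxy-5-(triisopropylsilyloxy)benzaldehyde | COc1cc(C=O)cc(O[Si](C(C)C)(C(C)C)C(C)C)c1OC | intermediate
7 | (5-ethynyl-2,3-dimethoxyphenoxy)triisopropylsilane | COc1cc(C#C)cc(O[Si](C(C)C)(C(C)C)C(C)C)c1OC | intermediate
8 | lithium acetylide of 7 | [Li]C#Cc1cc(OC)c(OC)c(O[Si](C(C)C)(C(C)C)C(C)C)c1 | intermediate
9 | (E)-5-(3,4-dimethoxy-5-triisopropylsilyloxyphenyl)-1-iodopent-1-en-4-yn-3-ol (racemic) | OC(/C=C/I)C#Cc1cc(OC)c(OC)c(O[Si](C(C)C)(C(C)C)C(C)C)c1 | intermediate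
10 | tert-butyl{[(E)-5-(3,4-dimethoxy-5-triisopropylsilyloxyphenyl)-1-iodopent-1-en-4-yn-3-yl]oxy}dimethylsilane (racemic) | CC(C)(C)[Si](C)(C)OC(/C=C/I)C#Cc1cc(OC)c(OC)c(O[Si](C(C)C)(C(C)C)C(C)C)c1 | intermediate
11 | dimethyl squarate | COC1=C(OC)C(=O)C1=O | starting material
12 | (E)-alkenyllithium from 10 | [Li]/C=C/C(O[Si](C)(C)C(C)(C)C)C#Cc1cc(OC)c(OC)c(O[Si](C(C)C)(C(C)C)C(C)C)c1 | intermediate
13 | lithium 1-alkenyl-2,3-dimethoxy-4-oxocyclobut-2-en-1-olate (adduct of 12 and 11) | COC1=C(OC)C(O[Li])(/C=C/C(O[Si](C)(C)C(C)(C)C)C#Cc2cc(OC)c(OC)c(O[Si](C(C)C)(C(C)C)C(C)C)c2)C1=O | intermediate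
14 | 4-[(E)-3-(tert-butyldimethylsilyloxy)-5-(3,4-dimethoxy-5-triisopropylsilyloxyphenyl)pent-1-en-4-ynyl]-2,3,4-trimethoxycyclobut-2-en-1-one (diastereomer mixture) | COC1=C(OC)C(OC)(/C=C/C(O[Si](C)(C)C(C)(C)C)C#Cc2cc(OC)c(OC)c(O[Si](C(C)C)(C(C)C)C(C)C)c2)C1=O | intermediate
15 | (3Z,5E)-7-(tert-butyldimethylsilyloxy)-9-(3,4-dimethoxy-5-triisopropylsilyloxyphenyl)-2,3,4-trimethoxynona-1,3,5-trien-8-yn-1-one (dienylketene) | O=C=C(OC)/C(OC)=C(OC)\C=C\C(O[Si](C)(C)C(C)(C)C)C#Cc1cc(OC)c(OC)c(O[Si](C(C)C)(C(C)C)C(C)C)c1 | intermediate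
16 | 6-[1-(tert-butyldimethylsilyloxy)-3-(3,4-dimethoxy-5-triisopropylsilyloxyphenyl)prop-2-ynyl]-2,3,4-trimethoxycyclohexa-2,4-dien-1-one | COC1=CC(C(O[Si](C)(C)C(C)(C)C)C#Cc2cc(OC)c(OC)c(O[Si](C(C)C)(C(C)C)C(C)C)c2)C(=O)C(OC)=C1OC | intermediate
17 | 6-[1-(tert-butyldimethylsilyloxy)-3-(3,4-dimethoxy-5-triisopropylsilyloxyphenyl)prop-2-ynyl]-2,3,4-trimethoxyphenol (racemic) | COc1cc(C(O[Si](C)(C)C(C)(C)C)C#Cc2cc(OC)c(OC)c(O[Si](C(C)C)(C(C)C)C(C)C)c2)c(O)c(OC)c1OC | intermediate
18 | 6-[1-hydroxy-3-(3-hydroxy-4,5-dimethoxyphenyl)prop-2-ynyl]-2,3,4-trimethoxyphenol (racemic) | COc1cc(C(O)C#Cc2cc(OC)c(OC)c(O)c2)c(O)c(OC)c1OC | intermediate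
19 | 1-(2-hydroxy-3,4,5-trimethoxyphenyl)-3-(3-hydroxy-4,5-dimethoxyphenyl)prop-2-yn-1-one | COc1cc(C(=O)C#Cc2cc(OC)c(OC)c(O)c2)c(O)c(OC)c1OC | intermediate
20 | 3-(diethylamino)-1-(2-hydroxy-3,4,5-trimethoxyphenyl)-3-(3-hydroxy-4,5-dimethoxyphenyl)prop-2-en-1-one | CCN(CC)C(=CC(=O)c1cc(OC)c(OC)c(OC)c1O)c1cc(OC)c(OC)c(O)c1 | intermediate
21 | 2-(3-hydroxy-4,5-dimethoxyphenyl)-6,7,8-trimethoxy-4H-chromen-4-one | COc1cc(-c2cc(=O)c3cc(OC)c(OC)c(OC)c3o2)cc(O)c1OC | target

**Step count and risks**
Total step count: 11. Longest linear sequence: 9 steps (steps 3 to 11, from aldehyde 5); the iodoacrolein branch (steps 1 and 2) joins at step 5.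

The three steps most likely to fail are steps 7, 8 and 10.

Step 7. Proton transfer from the doubly activated carbinol C–H (allylic, propargylic and silyloxy-bearing) to the alkenyllithium, or a second addition to the squarate, may erode the mono-adduct. The fallback brings in the aryl alkyne only after the four-membered ring exists. It sets out from (E)-3-iodoacrolein 4, which is acetalised with triethyl orthoformate and catalytic TsOH in ethanol to (E)-3,3-diethoxy-1-iodoprop-1-ene F1. Iodine–lithium exchange (t-BuLi, Et2O, −78 °C), addition to dimethyl squarate 11 and MeOTf trapping should give 4-[(E)-3,3-diethoxyprop-1-enyl]-2,3,4-trimethoxycyclobut-2-en-1-one F2. Mild hydrolysis (PPTS, acetone/water, rt) would release (E)-3-(1,2,3-trimethoxy-4-oxocyclobut-2-en-1-yl)prop-2-enal F3. Lithium acetylide 8 at −78 °C should add to the aldehyde in preference to the vinylogous ester carbonyl, giving 4-[(E)-5-(3,4-dimethoxy-5-triisopropylsilyloxyphenyl)-3-hydroxypent-1-en-4-ynyl]-2,3,4-trimethoxycyclobut-2-en-1-one F4. Silylation (TBSCl, imidazole) comes back to the route at 14.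

Step 8. Once the phenol has formed, thermal loss of silanol from the ortho-hydroxybenzylic silyl ether (an ortho-quinone methide pathway) or other degradation of the silyloxy enyne may compete at the ring-opening temperature. The fallback raises the side chain to the ketone oxidation level before the ring expansion, so that no benzylic leaving group is present. It sets out from 14: buffered Bu4NF/AcOH in THF should give 4-[(E)-3-hydroxy-5-(3-hydroxy-4,5-dimethoxyphenyl)pent-1-en-4-ynyl]-2,3,4-trimethoxycyclobut-2-en-1-one F5. Manganese dioxide then oxidises this allylic, propargylic alcohol to 4-[(E)-5-(3-hydroxy-4,5-dimethoxyphenyl)-3-oxopent-1-en-4-ynyl]-2,3,4-trimethoxycyclobut-2-en-1-one F6. Thermolysis of F6 in dilute toluene at 110 °C (the same 4π opening and 6π closure) should deliver ynone 19 directly, where the route is rejoined ahead of step 11.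

Step 10. Oxidation of the electron-rich ring A phenol (quinone formation) may outrun oxidation of the carbinol on the manganese dioxide surface. The fallback masks that phenol before the alcohol is freed and oxidised. It sets out from 17: Ac2O, pyridine and catalytic DMAP should give 6-[1-(tert-butyldimethylsilyloxy)-3-(3,4-dimethoxy-5-triisopropylsilyloxyphenyl)prop-2-ynyl]-2,3,4-trimethoxyphenyl acetate F7. HF·pyridine in THF/pyridine cleaves only the alkyl TBS ether, giving 6-[1-hydroxy-3-(3,4-dimethoxy-5-triisopropylsilyloxyphenyl)prop-2-ynyl]-2,3,4-trimethoxyphenyl acetate F8, which is oxidised at once with Dess–Martin periodinane (NaHCO3, CH2Cl2) to 6-[3-(3,4-dimethoxy-5-triisopropylsilyloxyphenyl)prop-2-ynoyl]-2,3,4-trimethoxyphenyl acetate F9. Et2NH in EtOH at 50 °C should remove the acetate by aminolysis and close ring C through the enaminone, giving 2-(3,4-dimethoxy-5-triisopropylsilyloxyphenyl)-6,7,8-trimethoxy-4H-chromen-4-one F10. Bu4NF in THF then comes back to the route at target 21.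

**Further compounds**
F1 | step 7 | (E)-3,3-diethoxy-1-iodoprop-1-ene | CCOC(OCC)/C=C/I
F2 | step 7 | 4-[(E)-3,3-diethoxyprop-1-enyl]-2,3,4-trimethoxycyclobut-2-en-1-one | CCOC(OCC)/C=C/C1(OC)C(OC)=C(OC)C1=O
F3 | step 7 | (E)-3-(1,2,3-trimethoxy-4-oxocyclobut-2-en-1-yl)prop-2-enal | O=C/C=C/C1(OC)C(OC)=C(OC)C1=O
F4 | step 7 | 4-[(E)-5-(3,4-dimethoxy-5-triisopropylsilyloxyphenyl)-3-hydroxypent-1-en-4-ynyl]-2,3,4-trimethoxycyclobut-2-en-1-one | COC1=C(OC)C(OC)(/C=C/C(O)C#Cc2cc(OC)c(OC)c(O[Si](C(C)C)(C(C)C)C(C)C)c2)C1=O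
F5 | step 8 | 4-[(E)-3-hydroxy-5-(3-hydroxy-4,5-dimethoxyphenyl)pent-1-en-4-ynyl]-2,3,4-trimethoxycyclobut-2-en-1-one | COC1=C(OC)C(OC)(/C=C/C(O)C#Cc2cc(OC)c(OC)c(O)c2)C1=O
F6 | step 8 | 4-[(E)-5-(3-hydroxy-4,5-dimethoxyphenyl)-3-oxopent-1-en-4-ynyl]-2,3,4-trimethoxycyclobut-2-en-1-one | COC1=C(OC)C(OC)(/C=C/C(=O)C#Cc2cc(OC)c(OC)c(O)c2)C1=O
F7 | step 10 | 6-[1-(tert-butyldimethylsilyloxy)-3-(3,4-dimethoxy-5-triisopropylsilyloxyphenyl)prop-2-ynyl]-2,3,4-trimethoxyphenyl acetate | COc1cc(C(O[Si](C)(C)C(C)(C)C)C#Cc2cc(OC)c(OC)c(O[Si](C(C)C)(C(C)C)C(C)C)c2)c(OC(C)=O)c(OC)c1OC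
F8 | step 10 | 6-[1-hydroxy-3-(3,4-dimethoxy-5-triisopropylsilyloxyphenyl)prop-2-ynyl]-2,3,4-trimethoxyphenyl acetate | COc1cc(C(O)C#Cc2cc(OC)c(OC)c(O[Si](C(C)C)(C(C)C)C(C)C)c2)c(OC(C)=O)c(OC)c1OC
F9 | step 10 | 6-[3-(3,4-dimethoxy-5-triisopropylsilyloxyphenyl)prop-2-ynoyl]-2,3,4-trimethoxyphenyl acetate | COc1cc(C(=O)C#Cc2cc(OC)c(OC)c(O[Si](C(C)C)(C(C)C)C(C)C)c2)c(OC(C)=O)c(OC)c1OC
F10 | step 10 | 2-(3,4-dimethoxy-5-triisopropylsilyloxyphenyl)-6,7,8-trimethoxy-4H-chromen-4-one | COc1cc(-c2cc(=O)c3cc(OC)c(OC)c(OC)c3o2)cc(O[Si](C(C)C)(C(C)C)C(C)C)c1OC
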